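## Structural features

The target is a flavonol: a 4H‑chromen‑4‑one in which benzo ring A is fused across C4a–C8a to pyranone ring C, and the 4‑hydroxyphenyl ring B hangs on C2 by a single C2–C1' bond. The periphery carries five oxygens: hydrogen sulfate esters on O3 (an enol oxygen of ring C) and on O7 (ring A), free hydroxyls at C5 and C4', and the C4 carbonyl. There is no stereocentre, so no adjacent stereocentres have to be related and the whole problem is one of regiochemistry. The fragile groups are the two sulfate monoesters, which solvolyse under acid (the free acid form catalyses its own hydrolysis), and the pyranone, which hydroxide can open by attack next to the ring oxygen. The real difficulty is to place sulfate on exactly O3 and O7 while O5 and O4' stay free. O5 is set apart by its hydrogen bond to the C4 carbonyl, but O4' needs a mask that can be removed after sulfation without touching S–O bonds. The feature exploited by the key step is that ring A is a resorcinol fused to the pyranone at C4a–C8a. Its six carbons map onto a pyranone C=C (C4a, C8a), a ketene (C8 and C5 with its oxygen) and an ynol ether (C6 and C7 with its oxygen), so a ketene/ynol ether benzannulation grows ring A with O5 free and O7 etherified from the outset.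

## Logic of the disconnections

22 ⇒ 20 (through 21). The benzylic C–O bond at O4' is restored and the two acidic sulfate protons are traded for ammonium counter‑ions. O4' must stay masked until both sulfates are in place, and the acid form is too labile to carry through a synthesis. The gain is a storable, organic‑soluble salt. The forward step must cleave the benzyl ether without touching S–O bonds, aryl C–O bonds or the C2=C3 bond, and must release the free acid cold.

20 ⇒ 19. The S–O bonds at O3 and O7 are cut, because the most fragile bonds should be made as late as possible. The gain is a neutral triol. The forward step must sulfate 3‑OH and 7‑OH and leave 5‑OH alone, which rests on the hydrogen bond from 5‑OH to C4=O.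

19 ⇒ 18. In the retrosynthetic sense the O3–CH2 bond of an acetal and the O7–CH2 bond of a silylethyl ether are added. The two oxygens destined for sulfate then carry groups that fall to one acid treatment while the O4' benzyl ether persists. In 18 every oxygen is in a distinct state (O5 free, O3 and O7 acid‑labile, O4' benzylated). The forward step must cleave an electron‑poor aryl ether without debenzylation and without alkylating ring A.

18 ⇒ 9 + 14 (key disconnection). The bonds C5–C6, C7–C8 and C4a–C5 are cut, and the C8–C8a bond is traced back to a 1,2‑shift from an acyl carbon. Ring A is thereby recognised as pyranone C=C + ketene + ynol ether. The bicyclic chromenone falls back to a monocyclic pyranone and a two‑carbon alkyne, and the two ring A oxygens arise differentiated. The forward step must generate the ketene without damaging the pyranone chromophore or the acetal CH2, must control the orientation of the alkyne, and must close at the only free carbon next to the ketene‑bearing carbon.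

9 ⇒ 7 (through 8). The C–C bond between the carbonyl carbon and the diazo carbon is cut, since acylation of a diazomethane equivalent is the shortest way to a terminal diazo ketone. The gain is a stable carboxylic acid. The forward step must activate the acid without HCl (because of the acetal) and must use a diazo reagent that is not explosive.

7 ⇒ 4 + 5 (through 6). The bond between pyranone C6 and C1' of ring B (the later C2–C1' bond) is cut, so ring B is attached as a whole by cross‑coupling to a vinylogous acyl bromide. The gain is convergence, with ring B bought already benzylated. The forward step must couple and then free the carboxyl in aqueous base without opening the pyranone.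

4 ⇒ 3 ⇒ 2 ⇒ 1. The acetal O–CH2 bond, the C6–Br bond and the ester O–CH3 bond are removed in turn. 1 already holds the pyranone with oxygen at the future C3, carbonyl at the future C4 and a carboxyl exactly where ring A must grow. The gain is a commercial starting material reached by three functional‑group steps. Bromination must occur only at C6, which is the one ring carbon ortho to the enolic hydroxyl.

14 ⇒ 10 + 11 (through 12 and 13). The O–C(sp) bond is cut, with the alkoxide as nucleophile and a chlorinated C2 unit as electrophile. The gain is two bulk chemicals joined in one pot. The forward step needs low temperature and an inert atmosphere throughout.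

## Other disconnections considered

Alternative 1: The cut is the C3–C4 bond of ring C. Going forward, dialdehyde A1 (an aryl ether that already contains O1–C2 and ring B) would be treated with a thiazolium salt and an amine base. The carbene would turn the ring A formyl group into an acyl anion equivalent that adds to the aliphatic formyl group, closing ring C as the racemic trans‑3‑hydroxychroman‑4‑one A2.
- In its favour: the step is metal‑free, runs near room temperature and needs neither light nor a diazo compound, so on safety it is the better of the two plans. Ring A comes from an inexpensive symmetric trioxygenated benzene, and the C3 oxygen is created in the bond‑forming event itself.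
- Against it here: the wanted orientation demands that the hindered, electron‑rich, doubly ortho‑substituted aromatic aldehyde become the nucleophile, while the more electrophilic and strongly enolisable α‑aryl α‑aryloxy aldehyde only accepts. The reverse polarity would give the ketol with carbonyl and hydroxyl interchanged, and A1 invites enolisation and self‑aldol reaction under base. A2 is at the dihydroflavonol oxidation level, so two stereocentres are made only to be destroyed and a separate C2–C3 dehydrogenation is needed before acid can unmask ring A and reach 19.
- Comparison: structurally it builds ring C onto a bought ring A, where the chosen plan builds ring A onto a bought ring C. Mechanistically it makes one bond by umpolung against three in a pericyclic cascade. Its decisive selectivity is not enforced by the substrate, whereas in the chosen plan the orientation is enforced by the polarity of the two partners. In steps to 19 the two plans are about equal (about four steps to A1, then cyclisation, dehydrogenation and deprotection), so the alternative offers better safety, no gain in length and a less secure key step.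

Alternative 2: The cuts are C4–C4a and O1–C2. Phloroglucinol A3 and the α‑benzoyloxy β‑keto ester A4 would be heated together without acid, neat or under microwave heating above 200 °C. C‑acylation of A3 by the ester carbon and condensation of a phenol oxygen with the ketone would give 3‑O‑benzoyl‑4'‑O‑benzylkaempferol A5, and mild aminolysis of the benzoate would then lead to 19.
- In its favour: A3 is bought, symmetric (no regiochemical question) and unprotected, and ring C with its C3 oxygen appears in one operation. In step economy this is clearly better than the chosen plan (about four steps to 19 against eight), and it is also free of diazo compounds and photochemistry.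
- Against it here: the forcing temperature is hard on this particular pair. A4 combines a benzyl ether with an α‑acyloxy β‑keto ester that can undergo acyl migration, transfer of its benzoate to the phenols of A3, and decarboxylative loss. Traces of acid divert the condensation to the coumarin mode, and α‑substituted β‑keto esters are the poorer partners in this reaction.
- Comparison: on structure, A5 has O5 and O7 both free and not differentiated by construction as they are in 18. Because the chelated 5‑OH differentiates itself at the sulfation stage, this is no handicap, and on this point the alternative is the equal of the chosen plan. On mechanism, an uncatalysed thermal condensation with several competing acyl‑transfer channels stands against a cascade that runs between 20 and 80 °C with predictable orientation. The alternative wins on brevity and loses on predictability.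

Alternative 3: The cuts are C2–C3 and O1–C2. Ester A6, an ortho‑aroyloxyaryl ketone whose α‑carbon carries a methoxymethoxy group, would be deprotonated with LiN(SiMe3)2. The ketone enolate attacks the neighbouring aryl ester (O‑to‑C aroyl shift) to give a 1,3‑diketone. Acid work‑up closes ring C by cyclodehydration and hydrolyses all three acetals, giving 4'‑O‑benzylkaempferol A7, which is identical with 19.
- In its favour: this is the classical and most dependable flavone construction, ionic and scalable in every step. It needs no light, no diazo compound and no chlorinated acetylene chemistry, so on safety and robustness it is better than the chosen plan. A6 should be about four steps from A3, so 19 would be reached in about five steps, which is also better step economy.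
- Against it here: the α‑oxygenated aryl ketone requires an electrophilic acylation of an A3 derivative with an oxygenated two‑carbon unit. The α‑oxygen must survive that acylation and still leave with acid at the end. The α‑alkoxy group makes the enolate more hindered and slows the acyl shift, and three acetals have to be installed with a chloromethyl ether.
- Comparison: on structure, O5 and O7 are again undifferentiated, which for this target is no drawback (equal to the chosen plan). On mechanism, a Claisen‑type acyl transfer is more predictable than a photochemical cascade whose outcome depends on the photostability of the pyranone. What the chosen plan offers in return is a ring A made de novo with its oxygen pattern fixed by mechanism, no electrophilic chemistry on a phloroglucinol, an O5 that never needs protection, and easy variation of ring A through other ynol ethers. It is not the shorter way to this particular target.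

Key step: step 7

Remark on the chemistry: the target is taken as the free bis(hydrogen sulfate) exactly as drawn; because that form hydrolyses autocatalytically, the sulfates are carried as triethylammonium salts and the free acid is released only in the last operation, cold.

Remark on the structures: the atom mapping of the benzannulation was checked and no structure needed correction; the acyl carbon of 9 becomes C5, its diazo carbon C8, and the terminal and oxygen‑bearing carbons of 14 become C6 and C7; besides the three ring‑forming bonds, the Wolff shift makes C8–C8a.

Remark on the design: three points were changed for safety and survival of the precursor. The chloromethyl ether for step 3 is made and consumed in solution. The diazo ketone is made with (trimethylsilyl)diazomethane from an acid chloride formed without HCl. The key step is driven by 450 nm light, which the diazo ketone absorbs but the pyranone, the O–CH2 groups and the product should not.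

## Route

Step 1
Reactants: 1 comenic acid (5‑hydroxy‑4‑oxo‑4H‑pyran‑2‑carboxylic acid)
Product: 2 methyl 5‑hydroxy‑4‑oxo‑4H‑pyran‑2‑carboxylate
Conditions: MeOH, H2SO4 (cat.), reflux
Reagents that add atoms: methanol, CO
Why: Fischer esterification; the carboxyl is the only group that reacts, and the ester keeps it inert through bromination, alkylation and cross‑coupling.

Step 2
Reactants: 2 methyl 5‑hydroxy‑4‑oxo‑4H‑pyran‑2‑carboxylate
Product: 3 methyl 6‑bromo‑5‑hydroxy‑4‑oxo‑4H‑pyran‑2‑carboxylate
Conditions: NBS (1.05 equiv), MeCN, 0 °C → rt
Reagents that add atoms: N‑bromosuccinimide, O=C1CCC(=O)N1Br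
Why: Electrophilic bromination of an enolic 5‑hydroxy‑4‑pyranone; C6 is the only ring carbon ortho to the hydroxyl and next to the ring oxygen, whereas C3 is deactivated by the ester, so substitution should occur at C6 alone.

Step 3
Reactants: 3 methyl 6‑bromo‑5‑hydroxy‑4‑oxo‑4H‑pyran‑2‑carboxylate
Product: 4 methyl 6‑bromo‑5‑(methoxymethoxy)‑4‑oxo‑4H‑pyran‑2‑carboxylate
Conditions: CH2(OMe)2, AcCl, ZnBr2 (cat.), toluene, rt; then 3, K2CO3, acetone, 0 °C → rt
Reagents that add atoms: chloromethyl methyl ether, COCCl (made in the flask from dimethoxymethane, COCOC, and acetyl chloride, CC(Cl)=O)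
Why: Williamson‑type O‑alkylation of the acidic enol to its methoxymethyl ether; the chloromethyl ether is generated in solution by acetal/acyl chloride exchange and consumed there, so the neat carcinogenic reagent is never handled, and carbonate is base enough for this vinylogous acid.

Step 4
Reactants: 4 methyl 6‑bromo‑5‑(methoxymethoxy)‑4‑oxo‑4H‑pyran‑2‑carboxylate, 5 4‑(benzyloxy)phenylboronic acid
Product: 7 6‑[4‑(benzyloxy)phenyl]‑5‑(methoxymethoxy)‑4‑oxo‑4H‑pyran‑2‑carboxylic acid, via the methyl ester 6 (not isolated)
Conditions: Pd(dppf)Cl2 (3 mol %), K2CO3 (3 equiv), 1,4‑dioxane/H2O 4:1, 80 °C; then LiOH (2 equiv), 0 °C → rt; then 1 M HCl to pH 3, 0 °C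
Reagents that add atoms: lithium hydroxide, [Li+].[OH-]
Why: Suzuki–Miyaura coupling at a C–Br bond that is a vinylogous acyl bromide and therefore adds readily to palladium, followed by saponification in the same pot, since the aqueous carbonate would partly hydrolyse the ester anyway; the carboxylate allows purification by extraction, and the brief cold acidification should spare the acetal.

Step 5
Reactants: 7 6‑[4‑(benzyloxy)phenyl]‑5‑(methoxymethoxy)‑4‑oxo‑4H‑pyran‑2‑carboxylic acid
Product: 9 2‑[4‑(benzyloxy)phenyl]‑6‑(diazoacetyl)‑3‑(methoxymethoxy)‑4H‑pyran‑4‑one, via the acid chloride 8 (not isolated)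
Conditions: Me2C=C(Cl)NMe2 (1.1 equiv), CH2Cl2, 0 °C → rt; then Me3SiCHN2 (2.2 equiv, hexanes), THF/MeCN 1:1, 0 °C → rt; evaporate, chromatograph
Reagents that add atoms: (trimethylsilyl)diazomethane, C[Si](C)(C)C=[N+]=[N-]
Why: The chloroenamine makes the acid chloride under neutral conditions (no HCl, so the acetal survives), and acylation of the silyl diazomethane with loss of Me3SiCl gives the terminal diazo ketone (Arndt–Eistert‑type acylation without diazomethane); the reagent is not explosive but is toxic on inhalation and is handled in a closed hood.

Step 6
Reactants: 10 2‑(trimethylsilyl)ethanol, 11 trichloroethylene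
Product: 14 [2‑(trimethylsilyl)ethoxy]acetylene, via dichlorovinyl ether 12 (not isolated), via lithium alkynyl ether 13 (not isolated)
Conditions: KH, THF, 0 °C; 11, −50 °C → rt; then n‑BuLi (2.5 equiv), −78 → −40 °C; MeOH, −78 °C → rt; distil at reduced pressure, store cold
Reagents that add atoms: none
Why: One‑pot Greene ynol ether synthesis: the potassium alkoxide and 11 give the (E)‑dichlorovinyl ether by elimination and anti addition, two equivalents of n‑BuLi effect dehydrochlorination and chlorine–lithium exchange to the lithium acetylide, and methanol protonates it; the chlorinated acetylene that passes through the first stage is never accumulated, and everything is kept cold under argon.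

Step 7
Reactants: 9 2‑[4‑(benzyloxy)phenyl]‑6‑(diazoacetyl)‑3‑(methoxymethoxy)‑4H‑pyran‑4‑one, 14 [2‑(trimethylsilyl)ethoxy]acetylene
Product: 18 4'‑O‑benzyl‑3‑O‑(methoxymethyl)‑7‑O‑[2‑(trimethylsilyl)ethyl]kaempferol, via pyranonylketene 15 (not isolated), via cyclobutenone 16 (not isolated), via dienylketene 17 (not isolated)
Conditions: 14 (2.5 equiv), toluene (degassed, 0.05 M), 450 nm LEDs, 20 °C; then 80 °C in the dark
Reagents that add atoms: none
Why: Light absorbed in the n→π* band of the diazo ketone expels N2 and the pyranonyl group shifts from the acyl carbon to the carbene carbon (Wolff rearrangement, which makes the C8–C8a bond), giving ketene 15. The electron‑rich alkyne 14 adds to the ketene C=C in a [2+2] cycloaddition, its terminal carbon bonding to the ketene carbonyl carbon (C5–C6) and its oxygen‑bearing carbon to the ketene CH (C7–C8), so that the four‑membered ring of 16 closes by cycloaddition. Warming opens 16 by conrotatory 4π electrocyclic cleavage of the old ketene σ bond to dienylketene 17; the opening is reversible and only the isomer with the pyranonyl group cis to the ketene carbon can go on, so material should drain through it. Ring A then closes by disrotatory 6π electrocyclisation of the ketene C=C, the enol ether C=C and the pyranone C5=C6 bond (C4a–C5 formed), and the resulting cyclohexadienone enolises to the 5‑phenol held by a hydrogen bond to C4=O. The closest known reaction type is the Danheiser benzannulation in its diazo ketone form, in which unsaturated and heteroaryl ketenes from a photochemical Wolff rearrangement combine with alkoxy‑ or siloxyalkynes. No stereocentre is set: the only one that appears, the ring carbon of 16 bearing the pyranonyl group, is erased on ring opening. The step needs regioselectivity in the cycloaddition, which the matched polarity of ketene (electrophilic carbonyl carbon) and ynol ether (nucleophilic terminal carbon) secures and which places O7 meta to the new 5‑OH, and a single site of closure, which is secured because the other neighbour of the ketene‑bearing pyranone carbon is the ring oxygen. Irradiation at 450 nm addresses only the diazo chromophore and so should spare the pyranone, the O–CH2 hydrogens at O3 and product 18, while the excess of 14 should outrun ketene dimerisation.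

Step 8
Reactants: 18 4'‑O‑benzyl‑3‑O‑(methoxymethyl)‑7‑O‑[2‑(trimethylsilyl)ethyl]kaempferol
Product: 19 4'‑O‑benzylkaempferol
Conditions: TFA/CH2Cl2 1:1, H2O (5 equiv), 0 °C → rt
Reagents that add atoms: none
Why: Acidolysis removes both groups in one operation: the acetal hydrolyses through an oxocarbenium ion that water intercepts, and the protonated silylethyl ether fragments with loss of ethene (β‑silyl effect); the aryl benzyl ether should persist because no soft nucleophile is present to assist its cleavage.

Step 9
Reactants: 19 4'‑O‑benzylkaempferol
Product: 20 bis(triethylammonium) 4'‑O‑benzylkaempferol 3,7‑disulfate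
Conditions: Et3N·SO3 (6 equiv), Et3N (6 equiv), MeCN, 60 °C; chromatography on Sephadex LH‑20 (MeOH)
Reagents that add atoms: sulfur trioxide–triethylamine complex, CC[N+](CC)(CC)S(=O)(=O)[O-]
Why: O‑Sulfation of phenolic and enolic hydroxyls with an amine–SO3 complex; 7‑OH (the most acidic) and 3‑OH should react, while 5‑OH, locked in a six‑membered hydrogen bond to C4=O, is the position known to resist these reagents, and the lipophilic ammonium salt can be purified before the last step.

Step 10
Reactants: 20 bis(triethylammonium) 4'‑O‑benzylkaempferol 3,7‑disulfate
Product: 22 kaempferol 3,7‑di‑O‑sulfate, via debenzylated bis(triethylammonium) salt 21 (not isolated)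
Conditions: H2 (1 atm), Pd/C (10 % palladium on carbon), MeOH, rt; filter; sulfonated polystyrene resin (H+ form), MeOH/H2O, 0 °C; freeze‑dry at once
Reagents that add atoms: none
Why: Catalytic hydrogenolysis of the aryl benzyl ether, under which sulfate S–O bonds, aryl C–O bonds and the pyranone C2=C3 bond should be inert, followed by cation exchange in the cold to replace the ammonium ions by protons; with no free amine present the catalyst should not be inhibited.

## Compound list

1 | comenic acid (5‑hydroxy‑4‑oxo‑4H‑pyran‑2‑carboxylic acid) | O=C(O)c1cc(=O)c(O)co1 | starting material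
2 | methyl 5‑hydroxy‑4‑oxo‑4H‑pyran‑2‑carboxylate | COC(=O)c1cc(=O)c(O)co1 | intermediate
3 | methyl 6‑bromo‑5‑hydroxy‑4‑oxo‑4H‑pyran‑2‑carboxylate | COC(=O)c1cc(=O)c(O)c(Br)o1 | intermediate
4 | methyl 6‑bromo‑5‑(methoxymethoxy)‑4‑oxo‑4H‑pyran‑2‑carboxylate | COC(=O)c1cc(=O)c(OCOC)c(Br)o1 | intermediate
5 | 4‑(benzyloxy)phenylboronic acid | OB(O)c1ccc(OCc2ccccc2)cc1 | starting material
6 | methyl 6‑[4‑(benzyloxy)phenyl]‑5‑(methoxymethoxy)‑4‑oxo‑4H‑pyran‑2‑carboxylate (formed in the flask) | COC(=O)c1cc(=O)c(OCOC)c(-c2ccc(OCc3ccccc3)cc2)o1 | intermediate
7 | 6‑[4‑(benzyloxy)phenyl]‑5‑(methoxymethoxy)‑4‑oxo‑4H‑pyran‑2‑carboxylic acid | O=C(O)c1cc(=O)c(OCOC)c(-c2ccc(OCc3ccccc3)cc2)o1 | intermediate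
8 | 6‑[4‑(benzyloxy)phenyl]‑5‑(methoxymethoxy)‑4‑oxo‑4H‑pyran‑2‑carbonyl chloride (formed in the flask) | O=C(Cl)c1cc(=O)c(OCOC)c(-c2ccc(OCc3ccccc3)cc2)o1 | intermediate
9 | 2‑[4‑(benzyloxy)phenyl]‑6‑(diazoacetyl)‑3‑(methoxymethoxy)‑4H‑pyran‑4‑one | [N-]=[N+]=CC(=O)c1cc(=O)c(OCOC)c(-c2ccc(OCc3ccccc3)cc2)o1 | intermediate
10 | 2‑(trimethylsilyl)ethanol | C[Si](C)(C)CCO | starting material
11 | trichloroethylene | ClC=C(Cl)Cl | starting material
12 | (E)‑1,2‑dichlorovinyl 2‑(trimethylsilyl)ethyl ether (formed in the flask) | C[Si](C)(C)CCO/C(Cl)=C\Cl | intermediate
13 | lithium [2‑(trimethylsilyl)ethoxy]acetylide (formed in the flask) | [Li]C#COCC[Si](C)(C)C | intermediate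
14 | [2‑(trimethylsilyl)ethoxy]acetylene | C#COCC[Si](C)(C)C | intermediate
15 | 2‑[4‑(benzyloxy)phenyl]‑3‑(methoxymethoxy)‑6‑(2‑oxoethenyl)‑4H‑pyran‑4‑one (ketene, formed in the flask) | O=C=Cc1cc(=O)c(OCOC)c(-c2ccc(OCc3ccccc3)cc2)o1 | intermediate
16 | 2‑[4‑(benzyloxy)phenyl]‑3‑(methoxymethoxy)‑6‑{4‑oxo‑2‑[2‑(trimethylsilyl)ethoxy]cyclobut‑2‑en‑1‑yl}‑4H‑pyran‑4‑one (racemic, formed in the flask) | O=C1C=C(OCC[Si](C)(C)C)C1c1cc(=O)c(OCOC)c(-c2ccc(OCc3ccccc3)cc2)o1 | intermediate
17 | 2‑[4‑(benzyloxy)phenyl]‑3‑(methoxymethoxy)‑6‑{(1E)‑4‑oxo‑2‑[2‑(trimethylsilyl)ethoxy]buta‑1,3‑dien‑1‑yl}‑4H‑pyran‑4‑one (pyranonyl group cis to the ketene carbon, formed in the flask) | O=C=C/C(OCC[Si](C)(C)C)=C\c1cc(=O)c(OCOC)c(-c2ccc(OCc3ccccc3)cc2)o1 | intermediate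
18 | 4'‑O‑benzyl‑3‑O‑(methoxymethyl)‑7‑O‑[2‑(trimethylsilyl)ethyl]kaempferol (2‑[4‑(benzyloxy)phenyl]‑5‑hydroxy‑3‑(methoxymethoxy)‑7‑[2‑(trimethylsilyl)ethoxy]‑4H‑chromen‑4‑one) | O=c1c(OCOC)c(-c2ccc(OCc3ccccc3)cc2)oc2cc(OCC[Si](C)(C)C)cc(O)c12 | intermediate
19 | 4'‑O‑benzylkaempferol (2‑[4‑(benzyloxy)phenyl]‑3,5,7‑trihydroxy‑4H‑chromen‑4‑one) | O=c1c(O)c(-c2ccc(OCc3ccccc3)cc2)oc2cc(O)cc(O)c12 | intermediate
20 | bis(triethylammonium) 4'‑O‑benzylkaempferol 3,7‑disulfate | CC[NH+](CC)CC.CC[NH+](CC)CC.O=c1c(OS(=O)(=O)[O-])c(-c2ccc(OCc3ccccc3)cc2)oc2cc(OS(=O)(=O)[O-])cc(O)c12 | intermediate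
21 | bis(triethylammonium) kaempferol 3,7‑disulfate (formed in the flask) | CC[NH+](CC)CC.CC[NH+](CC)CC.O=c1c(OS(=O)(=O)[O-])c(-c2ccc(O)cc2)oc2cc(OS(=O)(=O)[O-])cc(O)c12 | intermediate
22 | kaempferol 3,7‑di‑O‑sulfate (free bis(hydrogen sulfate)) | O=c1c(OS(=O)(=O)O)c(-c2ccc(O)cc2)oc2cc(OS(=O)(=O)O)cc(O)c12 | target

## Step count and risks

Total step count: 10. Longest linear sequence: 9 steps (steps 1, 2, 3, 4, 5, 7, 8, 9, 10 from 1); step 6 is a one‑step branch that joins at step 7.

Least certain steps:

Step 7 (key step). The most likely failures are loss of the ketene before the alkyne captures it (dimerisation or reaction with adventitious water), stalling at the cyclobutenone or dienylketene stage because closure onto the electron‑poor pyranone double bond is slow, and light‑induced degradation if the pyranone chromophore is excited after all. Partial thermal fragmentation of the excess ynol ether during the 80 °C stage is a further possibility. The fallback separates the Wolff rearrangement from the cycloaddition and removes light from the ring‑forming stage. It sets out from 9, which with PhCO2Ag (cat.) and Et3N in THF/H2O in the dark should undergo the silver‑promoted Wolff rearrangement with capture by water to give {6‑[4‑(benzyloxy)phenyl]‑5‑(methoxymethoxy)‑4‑oxo‑4H‑pyran‑2‑yl}acetic acid F1, kept cold to avoid decarboxylation. The chloroenamine of step 5 would convert it into {6‑[4‑(benzyloxy)phenyl]‑5‑(methoxymethoxy)‑4‑oxo‑4H‑pyran‑2‑yl}acetyl chloride F2. Slow addition of F2 to 14 and i‑Pr2NEt in toluene would regenerate ketene 15 by dehydrochlorination in the presence of its trap, and heating to 80 °C would carry 16 through 17. The fallback comes back to the route at 18.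

Step 5. The acylation may be incomplete because the silyl diazomethane is a weak nucleophile. Chloride or traces of acid may convert the diazo ketone into the chloromethyl ketone, and the acetal may be lost if HCl forms. The fallback replaces acylation of a diazoalkane by diazo transfer. It sets out from 8, which with MeZnCl and Pd(PPh3)4 (cat.) in THF (Negishi acylation) should give 6‑acetyl‑2‑[4‑(benzyloxy)phenyl]‑3‑(methoxymethoxy)‑4H‑pyran‑4‑one F3. Enolisation with LiN(SiMe3)2 at −78 °C and trapping with CF3CO2CH2CF3 would give 1‑{6‑[4‑(benzyloxy)phenyl]‑5‑(methoxymethoxy)‑4‑oxo‑4H‑pyran‑2‑yl}‑4,4,4‑trifluorobutane‑1,3‑dione F4. 4‑Acetamidobenzenesulfonyl azide, Et3N and one equivalent of water in MeCN would then effect detrifluoroacetylative diazo transfer. The fallback comes back to the route at 9, costs two more steps and avoids diazoalkane reagents altogether.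

Step 4. Hydroxide may add next to the ring oxygen and open the pyranone during saponification, the boronic acid may protodeboronate at 80 °C, and the acetal may suffer on acidification. The fallback changes the mode of ester cleavage from acyl substitution to alkyl–oxygen cleavage. It sets out from 4 and 5, coupled under anhydrous conditions (Pd(dppf)Cl2, CsF, dioxane) so that 6 is isolated. LiI in refluxing ethyl acetate would then remove the methyl group by attack of iodide at carbon, which cannot touch the ring, and cold acidification of the lithium carboxylate returns to the route at 7. This fallback makes no compound outside the list (F0).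

Step 8. Cleavage of the silylethyl ether may lag because O7 is an electron‑poor, weakly basic oxygen. Long exposure to acid may begin to remove the benzyl group, and formaldehyde‑derived electrophiles may alkylate C6 or C8 of ring A. The fallback removes the two groups by two different mechanisms. It sets out from 18, which with CsF in DMF at 80 °C should lose the silylethyl group by fluoride attack at silicon and β‑elimination, giving 4'‑O‑benzyl‑3‑O‑(methoxymethyl)kaempferol F5. HCl in MeOH at 40 °C would then take off the acetal as dimethoxymethane, and the fallback comes back to the route at 19.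

Step 9. Sulfation may stop short at the hindered 3‑OH or run on to O5 under forcing conditions, and charged regioisomers are hard to separate and to assign. The fallback uses a protected sulfate diester. It sets out from 19, which with Cl3CCH2OSO2Cl, Et3N and DMAP in THF should give the neutral 4'‑O‑benzylkaempferol 3,7‑bis(2,2,2‑trichloroethyl sulfate) F6, which can be purified on silica and whose substitution pattern can be verified before deprotection. Zn and HCO2NH4 in MeOH would remove both trichloroethyl groups by reductive elimination to give diammonium 4'‑O‑benzylkaempferol 3,7‑disulfate F7. Hydrogenolysis as in step 10 would give diammonium kaempferol 3,7‑disulfate F8, and the acid resin brings the fallback back to the route at 22.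

## Further compounds

F1 | step 7 | {6‑[4‑(benzyloxy)phenyl]‑5‑(methoxymethoxy)‑4‑oxo‑4H‑pyran‑2‑yl}acetic acid | OC(=O)Cc1cc(=O)c(OCOC)c(-c2ccc(OCc3ccccc3)cc2)o1
F2 | step 7 | {6‑[4‑(benzyloxy)phenyl]‑5‑(methoxymethoxy)‑4‑oxo‑4H‑pyran‑2‑yl}acetyl chloride | O=C(Cl)Cc1cc(=O)c(OCOC)c(-c2ccc(OCc3ccccc3)cc2)o1
F3 | step 5 | 6‑acetyl‑2‑[4‑(benzyloxy)phenyl]‑3‑(methoxymethoxy)‑4H‑pyran‑4‑one | CC(=O)c1cc(=O)c(OCOC)c(-c2ccc(OCc3ccccc3)cc2)o1
F4 | step 5 | 1‑{6‑[4‑(benzyloxy)phenyl]‑5‑(methoxymethoxy)‑4‑oxo‑4H‑pyran‑2‑yl}‑4,4,4‑trifluorobutane‑1,3‑dione | O=C(CC(=O)C(F)(F)F)c1cc(=O)c(OCOC)c(-c2ccc(OCc3ccccc3)cc2)o1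
F0 | step 4 | none | none
F5 | step 8 | 4'‑O‑benzyl‑3‑O‑(methoxymethyl)kaempferol | O=c1c(OCOC)c(-c2ccc(OCc3ccccc3)cc2)oc2cc(O)cc(O)c12
F6 | step 9 | 4'‑O‑benzylkaempferol 3,7‑bis(2,2,2‑trichloroethyl sulfate) | O=c1c(OS(=O)(=O)OCC(Cl)(Cl)Cl)c(-c2ccc(OCc3ccccc3)cc2)oc2cc(OS(=O)(=O)OCC(Cl)(Cl)Cl)cc(O)c12
F7 | step 9 | diammonium 4'‑O‑benzylkaempferol 3,7‑disulfate | [NH4+].[NH4+].O=c1c(OS(=O)(=O)[O-])c(-c2ccc(OCc3ccccc3)cc2)oc2cc(OS(=O)(=O)[O-])cc(O)c12
F8 | step 9 | diammonium kaempferol 3,7‑disulfate | [NH4+].[NH4+].O=c1c(OS(=O)(=O)[O-])c(-c2ccc(O)cc2)oc2cc(OS(=O)(=O)[O-])cc(O)c12
A1 | alternative 1 | 2‑{1‑[4‑(benzyloxy)phenyl]‑2‑oxoethoxy}‑4,6‑bis(methoxymethoxy)benzaldehyde (racemic) | O=CC(Oc1cc(OCOC)cc(OCOC)c1C=O)c1ccc(OCc2ccccc2)cc1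
A2 | alternative 1 | trans‑4'‑O‑benzyl‑5,7‑bis‑O‑(methoxymethyl)dihydrokaempferol (racemic, 2R,3R drawn) | c1ccccc1COc1ccc(cc1)[C@@H]1[C@H](C(=O)c2c(OCOC)cc(OCOC)cc2O1)O
A3 | alternative 2 | phloroglucinol | Oc1cc(O)cc(O)c1
A4 | alternative 2 | ethyl 2‑(benzoyloxy)‑3‑[4‑(benzyloxy)phenyl]‑3‑oxopropanoate (racemic) | CCOC(=O)C(OC(=O)c1ccccc1)C(=O)c1ccc(OCc2ccccc2)cc1
A5 | alternative 2 | 3‑O‑benzoyl‑4'‑O‑benzylkaempferol | O=c1c(OC(=O)c2ccccc2)c(-c2ccc(OCc3ccccc3)cc2)oc2cc(O)cc(O)c12
A6 | alternative 3 | 2‑[(methoxymethoxy)acetyl]‑3,5‑bis(methoxymethoxy)phenyl 4‑(benzyloxy)benzoate | COCOCC(=O)c1c(OCOC)cc(OCOC)cc1OC(=O)c1ccc(OCc2ccccc2)cc1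
A7 | alternative 3 | 4'‑O‑benzylkaempferol (identical with 19) | O=c1c(O)c(-c2ccc(OCc3ccccc3)cc2)oc2cc(O)cc(O)c12
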